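**Assumptions:** The target SMILES has no stereocenters and no defined axial configuration. It is the C2-symmetric 7,7'-dihydroxy-4,4'-dimethoxy-5,5'-dimethyl-8,8'-bicoumarin, and I treat the biaryl axis as unspecified and obtained racemic. No stereocenter needs to be set.

## Retrosynthetic overview
1. Disconnect the C8–C8' biaryl bond. It comes from homocoupling of the 8-iodo-7-hydroxycoumarin **7**, which fixes the regiochemistry at C8 rather than C6.
2. **7** comes from regioselective iodination of 7-hydroxy-4-methoxy-5-methylcoumarin **5**.
3. **5** comes from selective O-methylation of the much more acidic 4-OH of 4,7-dihydroxy-5-methylcoumarin **3**.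
4. **3** comes from a one-pot Pechmann-type condensation/cyclisation of orcinol with malonic acid. This forms the pyranone ring last, and its regiochemistry places the 7-OH and 5-Me.

## Forward route

**Step 1**
Reactants: **1** orcinol (5-methylbenzene-1,3-diol); **2** malonic acid
Product: **3** 4,7-dihydroxy-5-methylcoumarin
Conditions: anhydrous ZnCl2, POCl3, 65–70 °C, 2 h; aqueous workup
Reagents that add atoms: none beyond the two reactants (ZnCl2 and POCl3 are not retained)
Why: Pechmann-type C-acylation at the ring carbon para to one OH and ortho to the other, followed by lactonisation, gives the 7-hydroxy-5-methyl pattern. The minor 5-hydroxy-7-methyl isomer is removed by chromatography or recrystallisation. There is no stereocenter.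

**Step 2**
Reactants: **3**; **4** trimethylsilyldiazomethane
Product: **5** 7-hydroxy-4-methoxy-5-methylcoumarin
Conditions: TMSCHN2 (1.1 equiv), MeOH/toluene, 0 °C → rt, 3 h
Reagents that add atoms: TMSCHN2, `C[Si](C)(C)C=[N+]=[N-]`, which adds one CH3
Why: The vinylogous-acid 4-OH (pKa about 4) protonates TMSCHN2 and is methylated selectively, while the less acidic 7-phenol (pKa about 8) is untouched under these base-free conditions (acid–base-selective O-methylation).

**Step 3**
Reactants: **5**; **6** N-iodosuccinimide
Product: **7** 8-iodo-7-hydroxy-4-methoxy-5-methylcoumarin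
Conditions: NIS (1.05 equiv), MeCN, 0 °C → rt, 2 h
Reagents that add atoms: NIS, `O=C1CCC(=O)N1I`, which adds I
Why: Electrophilic aromatic iodination occurs ortho to the strongly activating 7-OH. C8 is activated by both the 7-OH and the ring oxygen and is less hindered than C6, which sits next to the 5-methyl group.

**Step 4**
Reactants: **7**; **8** bis(pinacolato)diboron
Product: **9** target, 7,7'-dihydroxy-4,4'-dimethoxy-5,5'-dimethyl-8,8'-bicoumarin
Conditions: B2pin2 (0.55 equiv), Pd(OAc)2 (5 mol%), SPhos (10 mol%), K3PO4, dioxane/H2O 10:1, 90 °C, 12 h
Reagents that add atoms: none retained. B2pin2 converts half of the iodide to ArBpin in situ, and the boron ends up as pinB–I / borate.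
Why: One-pot Miyaura borylation followed by Suzuki–Miyaura coupling of the remaining aryl iodide joins the two C8 positions. The free phenol, the methyl enol ether and the lactone survive the mild base. The axis is formed without stereocontrol.

## Checks
- **Target match:** Each half of **9** is `COc1cc(=O)oc2c(*)c(O)cc(C)c12`, which is the same as each half of the target SMILES. Ring sizes (6/6 coumarin), 4-OMe, 5-Me, 7-OH and the 8,8' link all match.
- **Atom balance:**
  - Step 1: C7H8O2 + C3H4O4 → C10H8O4 + 2 H2O.
  - Step 2: C10H8O4 + CH2 → C11H10O4.
  - Step 3: C11H10O4 → C11H9IO4.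
  - Step 4: 2 C11H9IO4 → C22H18O8 (the target formula) with loss of 2 I.
- **Functional group survival:** No step uses strongly basic, nucleophilic or demethylating conditions, so the 4-OMe (a vinylogous ester), the lactone and the phenol survive.
- **Stereochemistry:** There are no stereocenters, and nothing in the route could scramble the biaryl axis.

## Compound list
1 | orcinol | `Cc1cc(O)cc(O)c1` | starting material
2 | malonic acid | `OC(=O)CC(=O)O` | starting material
3 | 4,7-dihydroxy-5-methylcoumarin | `Cc1cc(O)cc2oc(=O)cc(O)c12` | intermediate
4 | trimethylsilyldiazomethane | `C[Si](C)(C)C=[N+]=[N-]` | starting material (reagent)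
5 | 7-hydroxy-4-methoxy-5-methylcoumarin | `COc1cc(=O)oc2cc(O)cc(C)c12` | intermediate
6 | N-iodosuccinimide | `O=C1CCC(=O)N1I` | starting material (reagent)
7 | 8-iodo-7-hydroxy-4-methoxy-5-methylcoumarin | `COc1cc(=O)oc2c(I)c(O)cc(C)c12` | intermediate
8 | bis(pinacolato)diboron | `CC1(C)OB(OC1(C)C)B1OC(C)(C)C(C)(C)O1` | starting material (reagent)
9 | 7,7'-dihydroxy-4,4'-dimethoxy-5,5'-dimethyl-8,8'-bicoumarin (axis unspecified) | `COc1cc(=O)oc2c(-c3c(O)cc(C)c4c(OC)cc(=O)oc34)c(O)cc(C)c12` | target

**Total steps:** 4. **Longest linear sequence:** 4 (1 → 3 → 5 → 7 → 9).

## Three steps most likely to fail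
1. **Step 4 (hindered tetra-ortho-substituted biaryl coupling).** Protodeiodination or protodeboronation of the o-hydroxyaryl species may lower the yield. Fallback: skip the iodide and oxidatively couple **5** directly (CuCl/TMEDA, O2, or FeCl3). This relies on the 5-methyl group blocking C6 to favour C8.
2. **Step 3 (regioselectivity).** Iodination may compete at C6 or at C3 of the enol ether. Fallback: install the C8 substituent by a different route, such as ortho-bromination of a 7-OH-protected **5** or a directed ortho-metalation, then carry that halide into the coupling.
3. **Step 1 (Pechmann regiochemistry and yield).** The 5-hydroxy-7-methyl regioisomer may form in significant amounts. Fallback: start from 2,4-dihydroxy-6-methylacetophenone and use NaH/dimethyl carbonate to build the 4-hydroxycoumarin. This fixes the 5-Me/7-OH pattern by construction.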